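Ring C is cut into a three-atom aryl unit C4–C4a–C8a (ring A) and a three-atom enolate unit O1–C2–C3. The key step is a one-pot C-acylation/intramolecular SNAr annulation: the lithium enolate of 4'-(benzyloxy)acetophenone is acylated at C3 by a 2-fluorobenzoyl chloride that already carries the C8 benzyl group, and the resulting diketonate oxygen O1 displaces fluoride at C8a, closing the pyranone and completing the flavone skeleton. It exploits the ring C motif in which the C4 carbonyl sits ortho to the O1-bearing C8a of ring A: C4 is first the acyl electrophile, then the SNAr activator. C2 and C3 are then set by asymmetric conjugate reduction and Rubottom oxidation.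

Key step: step 6

Assumption: compounds 1, 3 and 8 and all reagents are taken as commercially available, and (S)-DTBM-SEGPHOS is taken as the ligand antipode that leads to the 2S flavanone (its antipode would be used, with no other change, if a first run showed the opposite sense).

Step 1
Reactants: 1 5-fluororesorcinol
Product: 2 1,3-bis(benzyloxy)-5-fluorobenzene
Conditions: BnBr, K2CO3, DMF, 60 °C
Reagents that add atoms: benzyl bromide (BrCc1ccccc1)
Why: Williamson etherification of both phenols should proceed cleanly and installs the benzyl ethers that are removed together in the last step.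

Step 2
Reactants: 2 1,3-bis(benzyloxy)-5-fluorobenzene; 3 [4-(benzyloxy)phenyl]methanol
Product: 4 1,5-bis(benzyloxy)-2-[4-(benzyloxy)benzyl]-3-fluorobenzene
Conditions: Sc(OTf)3 (5 mol%), MeNO2, 0 °C to rt, 2 in excess (2.5 equiv)
Reagents that add atoms: none
Why: In this Friedel–Crafts benzylation the stabilized 4-(benzyloxy)benzyl cation should attack the resorcinol diether ring para to one benzyloxy group and next to the small fluorine rather than at the crowded position between the two benzyloxy groups, the excess of 2 suppressing a second alkylation.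

Step 3
Reactants: 4 1,5-bis(benzyloxy)-2-[4-(benzyloxy)benzyl]-3-fluorobenzene
Product: 5 4,6-bis(benzyloxy)-3-[4-(benzyloxy)benzyl]-2-fluorobenzaldehyde
Conditions: POCl3, DMF, 0 °C to 60 °C; then H2O
Reagents that add atoms: N,N-dimethylformamide (CN(C)C=O); water (O)
Why: Vilsmeier–Haack formylation should occur at the remaining position that is para to a benzyloxy group and flanked by fluorine, the alternative site between two benzyloxy groups being the more hindered, and the less activated benzyl ring should not react.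

Step 4
Reactants: 5 4,6-bis(benzyloxy)-3-[4-(benzyloxy)benzyl]-2-fluorobenzaldehyde
Product: 6 4,6-bis(benzyloxy)-3-[4-(benzyloxy)benzyl]-2-fluorobenzoic acid
Conditions: NaClO2, NaH2PO4, 2-methyl-2-butene, t-BuOH/THF/H2O, rt
Reagents that add atoms: sodium chlorite ([Na+].[O-]Cl=O)
Why: Pinnick oxidation converts hindered, electron-rich aryl aldehydes into acids, and the alkene scavenger removes hypochlorous acid before it can chlorinate the arene rings.

Step 5
Reactants: 6 4,6-bis(benzyloxy)-3-[4-(benzyloxy)benzyl]-2-fluorobenzoic acid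
Product: 7 4,6-bis(benzyloxy)-3-[4-(benzyloxy)benzyl]-2-fluorobenzoyl chloride
Conditions: (COCl)2, DMF (cat.), CH2Cl2, 0 °C to rt
Reagents that add atoms: oxalyl chloride (O=C(Cl)C(Cl)=O)
Why: Acid chloride formation through the catalytic chloroiminium species is mild enough to leave the benzyl ethers intact, and the crude chloride is used directly.

Step 6
Reactants: 7 4,6-bis(benzyloxy)-3-[4-(benzyloxy)benzyl]-2-fluorobenzoyl chloride; 8 1-[4-(benzyloxy)phenyl]ethan-1-one
Product: 10 5,7-bis(benzyloxy)-8-[4-(benzyloxy)benzyl]-2-[4-(benzyloxy)phenyl]-4H-chromen-4-one, via 1,3-diketone 9 (not isolated)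
Conditions: 8, LiN(SiMe3)2 (2.2 equiv), THF, −78 °C; then 7, −78 °C to rt; then DMF, 100 °C
Reagents that add atoms: none
Why: The lithium enolate of 8 should be C-acylated by 7 in a crossed Claisen-type condensation, the second equivalent of LiN(SiMe3)2 converts diketone 9 into its enolate, and on heating in DMF the enolate oxygen on the ring B side adds to C8a, ortho to the new C4 carbonyl, and expels fluoride by addition–elimination. The closest known reaction type is the tandem C-acylation/SNAr synthesis of chromones and 4-quinolones from 2-halobenzoyl chlorides and enolates. Ring C closes by intramolecular O-arylation, a six-membered (6-exo) attack of O1 on C8a through a Meisenheimer intermediate, driven by formation of the 4-pyranone and loss of LiF. No stereocenter is formed, since C2 and C3 emerge trigonal and are set in steps 7 and 8. The step needs C- over O-acylation, secured by the lithium counter-ion in THF at low temperature, and displacement of fluoride only, secured because fluorine is the sole leaving group ortho to the carbonyl while the benzyloxy groups at C5 and C7 are meta to C8a and do not donate into the carbon under attack. Attack through carbon instead of oxygen is excluded because it would give a four-membered ring.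

Step 7
Reactants: 10 5,7-bis(benzyloxy)-8-[4-(benzyloxy)benzyl]-2-[4-(benzyloxy)phenyl]-4H-chromen-4-one
Product: 12 (2S)-5,7-bis(benzyloxy)-8-[4-(benzyloxy)benzyl]-2-[4-(benzyloxy)phenyl]chroman-4-one, via silyl enol ether 11 (not isolated)
Conditions: Cu(OAc)2 (5 mol%), (S)-DTBM-SEGPHOS (5.5 mol%), (EtO)2MeSiH (1.5 equiv), toluene, 0 °C to rt; then 1 M HCl, THF
Reagents that add atoms: none
Why: The bisphosphine-ligated copper hydride (monovalent copper, formed from Cu(OAc)2 and the silane) should deliver hydride to one face of C2 in a known asymmetric conjugate reduction of chromone-type enones, the chiral ligand setting the 2S center, while trapping as silyl enol ether 11 shields C4 from 1,2-reduction until the mild acidic work-up.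

Step 8
Reactants: 12 (2S)-5,7-bis(benzyloxy)-8-[4-(benzyloxy)benzyl]-2-[4-(benzyloxy)phenyl]chroman-4-one
Product: 15 (2R,3R)-5,7-bis(benzyloxy)-8-[4-(benzyloxy)benzyl]-2-[4-(benzyloxy)phenyl]-3-hydroxychroman-4-one, via trimethylsilyl enol ether 13 (not isolated), via silyloxy epoxide 14 (not isolated)
Conditions: Me3SiOTf, Et3N, CH2Cl2, 0 °C; evaporation, pentane filtration; then DMDO, acetone/CH2Cl2, −40 °C to 0 °C; then aq. citric acid, THF, rt
Reagents that add atoms: dimethyldioxirane (CC1(C)OO1)
Why: Soft enolization avoids the ring-opening of a free enolate, and Rubottom oxidation of the enol ether with DMDO should occur on the C3 face anti to the C2 aryl group, so that hydrolysis of the silyloxy epoxide gives the 2,3-trans (2R,3R) ketol with C2 untouched.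

Step 9
Reactants: 15 (2R,3R)-5,7-bis(benzyloxy)-8-[4-(benzyloxy)benzyl]-2-[4-(benzyloxy)phenyl]-3-hydroxychroman-4-one
Product: 16 (2R,3R)-3,5,7-trihydroxy-8-(4-hydroxybenzyl)-2-(4-hydroxyphenyl)chroman-4-one
Conditions: H2 (1 atm), Pd/C, EtOAc/MeOH, rt
Reagents that add atoms: none
Why: Hydrogenolysis of the four benzyl ethers under neutral conditions, stopped at complete debenzylation, should leave the diarylmethane, the C4 ketone, the C2–O1 bond and both stereocenters intact.

Compound list
1 | 5-fluororesorcinol (5-fluorobenzene-1,3-diol) | Oc1cc(O)cc(F)c1 | starting material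
2 | 1,3-bis(benzyloxy)-5-fluorobenzene | Fc1cc(OCc2ccccc2)cc(OCc2ccccc2)c1 | intermediate
3 | [4-(benzyloxy)phenyl]methanol | OCc1ccc(OCc2ccccc2)cc1 | starting material
4 | 1,5-bis(benzyloxy)-2-[4-(benzyloxy)benzyl]-3-fluorobenzene | Fc1cc(OCc2ccccc2)cc(OCc2ccccc2)c1Cc1ccc(OCc2ccccc2)cc1 | intermediate
5 | 4,6-bis(benzyloxy)-3-[4-(benzyloxy)benzyl]-2-fluorobenzaldehyde | O=Cc1c(F)c(Cc2ccc(OCc3ccccc3)cc2)c(OCc2ccccc2)cc1OCc1ccccc1 | intermediate
6 | 4,6-bis(benzyloxy)-3-[4-(benzyloxy)benzyl]-2-fluorobenzoic acid | OC(=O)c1c(F)c(Cc2ccc(OCc3ccccc3)cc2)c(OCc2ccccc2)cc1OCc1ccccc1 | intermediate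
7 | 4,6-bis(benzyloxy)-3-[4-(benzyloxy)benzyl]-2-fluorobenzoyl chloride | ClC(=O)c1c(F)c(Cc2ccc(OCc3ccccc3)cc2)c(OCc2ccccc2)cc1OCc1ccccc1 | intermediate
8 | 1-[4-(benzyloxy)phenyl]ethan-1-one | CC(=O)c1ccc(OCc2ccccc2)cc1 | starting material
9 | 1-{4,6-bis(benzyloxy)-3-[4-(benzyloxy)benzyl]-2-fluorophenyl}-3-[4-(benzyloxy)phenyl]propane-1,3-dione | O=C(CC(=O)c1ccc(OCc2ccccc2)cc1)c1c(F)c(Cc2ccc(OCc3ccccc3)cc2)c(OCc2ccccc2)cc1OCc1ccccc1 | intermediate
10 | 5,7-bis(benzyloxy)-8-[4-(benzyloxy)benzyl]-2-[4-(benzyloxy)phenyl]-4H-chromen-4-one | O=c1cc(-c2ccc(OCc3ccccc3)cc2)oc2c(Cc3ccc(OCc4ccccc4)cc3)c(OCc3ccccc3)cc(OCc3ccccc3)c12 | intermediate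
11 | (2S)-5,7-bis(benzyloxy)-8-[4-(benzyloxy)benzyl]-2-[4-(benzyloxy)phenyl]-4-[diethoxy(methyl)silyloxy]-2H-chromene | CCO[Si](C)(OCC)OC1=C[C@@H](c2ccc(OCc3ccccc3)cc2)Oc2c(Cc3ccc(OCc4ccccc4)cc3)c(OCc3ccccc3)cc(OCc3ccccc3)c12 | intermediate
12 | (2S)-5,7-bis(benzyloxy)-8-[4-(benzyloxy)benzyl]-2-[4-(benzyloxy)phenyl]chroman-4-one | O=C1c2c(OCc3ccccc3)cc(OCc3ccccc3)c(Cc3ccc(OCc4ccccc4)cc3)c2O[C@H](c2ccc(OCc3ccccc3)cc2)C1 | intermediate
13 | (2S)-5,7-bis(benzyloxy)-8-[4-(benzyloxy)benzyl]-2-[4-(benzyloxy)phenyl]-4-(trimethylsilyloxy)-2H-chromene | C[Si](C)(C)OC1=C[C@@H](c2ccc(OCc3ccccc3)cc2)Oc2c(Cc3ccc(OCc4ccccc4)cc3)c(OCc3ccccc3)cc(OCc3ccccc3)c12 | intermediate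
14 | (2R,3R,4R)-5,7-bis(benzyloxy)-8-[4-(benzyloxy)benzyl]-2-[4-(benzyloxy)phenyl]-3,4-epoxy-4-(trimethylsilyloxy)chromane, epoxide oxygen trans to the C2 aryl group | C[Si](C)(C)O[C@]12c3c(OCc4ccccc4)cc(OCc4ccccc4)c(Cc4ccc(OCc5ccccc5)cc4)c3O[C@H](c3ccc(OCc4ccccc4)cc3)[C@H]1O2 | intermediate
15 | (2R,3R)-5,7-bis(benzyloxy)-8-[4-(benzyloxy)benzyl]-2-[4-(benzyloxy)phenyl]-3-hydroxychroman-4-one | O=C1c2c(OCc3ccccc3)cc(OCc3ccccc3)c(Cc3ccc(OCc4ccccc4)cc3)c2O[C@H](c2ccc(OCc3ccccc3)cc2)[C@H]1O | intermediate
16 | (2R,3R)-3,5,7-trihydroxy-8-(4-hydroxybenzyl)-2-(4-hydroxyphenyl)chroman-4-one | O=C1c2c(O)cc(O)c(Cc3ccc(O)cc3)c2O[C@H](c2ccc(O)cc2)[C@H]1O | target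

Total step count: 9
Longest linear sequence: 9 steps (1 to 16; compounds 3 and 8 enter as purchased materials)

Steps most likely to fail

Step 7. The electron-rich 5,7-dialkoxychromone may add hydride too slowly, the C4 carbonyl may be reduced as well, or the facial selectivity at C2 may be insufficient. The fallback sets out from flavone 10 and replaces conjugate hydride transfer by full hydrogenation followed by reoxidation. Asymmetric hydrogenation with Ru(cod)(2-methylallyl)2 and a chiral imidazolinylidene ligand (generated from its tetrafluoroborate salt with KOtBu) under H2 pressure should reduce both the C2=C3 bond and the C4 carbonyl to the 2,4-cis alcohol (2S,4S)-5,7-bis(benzyloxy)-8-[4-(benzyloxy)benzyl]-2-[4-(benzyloxy)phenyl]chroman-4-ol F1. Oxidation of the C4 alcohol with Dess–Martin periodinane in CH2Cl2 then returns the route at flavanone 12.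

Step 6. The hindered 2,6-disubstituted aroyl chloride may acylate the enolate on oxygen, or the lithium diketonate may displace fluoride too slowly. The fallback sets out from aldehyde 5 and ketone 8 and forms the two bonds in separate operations. Aldol addition of the lithium enolate of 8 (LiN(SiMe3)2, THF, −78 °C) to 5 should give the racemic β-hydroxy ketone 1-[4-(benzyloxy)phenyl]-3-{4,6-bis(benzyloxy)-3-[4-(benzyloxy)benzyl]-2-fluorophenyl}-3-hydroxypropan-1-one F2. Dess–Martin oxidation gives diketone 9, now isolated, and K2CO3 in DMF at 100 °C closes ring C by fluoride displacement, returning the route at flavone 10.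

Step 2. The benzyl cation may attack between the two benzyloxy groups, the product may be alkylated a second time, or the benzylic alcohol may condense with itself. The fallback sets out from 2 and builds the diarylmethane by carbonyl addition and deoxygenation. Vilsmeier–Haack formylation of 2 (POCl3, DMF) should give 2,4-bis(benzyloxy)-6-fluorobenzaldehyde F3, whose positional purity is easily secured at this stage. Addition of 4-(benzyloxy)phenylmagnesium bromide in THF gives the racemic carbinol [2,4-bis(benzyloxy)-6-fluorophenyl][4-(benzyloxy)phenyl]methanol F4. Ionic deoxygenation with Et3SiH and CF3CO2H in CH2Cl2 at 0 °C then returns the route at compound 4.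

Further compounds
F1 | step 7 | (2S,4S)-5,7-bis(benzyloxy)-8-[4-(benzyloxy)benzyl]-2-[4-(benzyloxy)phenyl]chroman-4-ol | O[C@@H]1c2c(OCc3ccccc3)cc(OCc3ccccc3)c(Cc3ccc(OCc4ccccc4)cc3)c2O[C@H](c2ccc(OCc3ccccc3)cc2)C1
F2 | step 6 | 1-[4-(benzyloxy)phenyl]-3-{4,6-bis(benzyloxy)-3-[4-(benzyloxy)benzyl]-2-fluorophenyl}-3-hydroxypropan-1-one (racemic) | O=C(CC(O)c1c(F)c(Cc2ccc(OCc3ccccc3)cc2)c(OCc2ccccc2)cc1OCc1ccccc1)c1ccc(OCc2ccccc2)cc1
F3 | step 2 | 2,4-bis(benzyloxy)-6-fluorobenzaldehyde | O=Cc1c(F)cc(OCc2ccccc2)cc1OCc1ccccc1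
F4 | step 2 | [2,4-bis(benzyloxy)-6-fluorophenyl][4-(benzyloxy)phenyl]methanol (racemic) | OC(c1ccc(OCc2ccccc2)cc1)c1c(F)cc(OCc2ccccc2)cc1OCc1ccccc1
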